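The earlier runs and the new flask are calculated for substances that don't exist, noise included.

Count the half-lives in Saturday's flask, which is the flask asked about, before turning any of its settings.

- Saturday's: L 0.20 M; G 0.40 M; J 0.20 M; the very flask that is asked about, followed so far
- flask: L 0.20 M; G 0.400 M; J 0.200 M; time 12 h

Saturday's run (percent of the L charged)

| time / h | E / % | L / % |
|---|---|---|
| 0.250 | 3.5 | 90.5 |
| 0.667 | 6.9 | 86.6 |
| 1.33 | 10.2 | 83.9 |
| 2.00 | 10.6 | 83.0 |
| 3.00 | 11.4 | 81.7 |
| 4.00 | 11.6 | 81.9 |

(scatter of a reading: 0.5 percentage points)

- which holds at 12 h: what has brought the reaction to rest, or that it has not come to rest (for what has run out or reacted, a solid counts together with what of it has only dissolved) (G has run out first / forward and back rates have come level / it is still moving / all of L has reacted)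
- how much E there is at 12 h, in percent of the L charged

- given per volume of solution although it is solid: L
- the numbers in the tables scatter with a standard deviation of 0.5 percentage points
- at the start none of L is in solution
- what has only dissolved of L counts as not reacted
- the reaction counts as stopped when no species that holds the L changes by six tenths of a point or more over the second half of the time

Time comes first. In Saturday's flask E reads 6.9 % at 0.667 h and 11.6 % at 4.00 h. Taking the last reading as the plateau, the gap to it halves every 0.512 h, so 12 h holds 23.4 such half-lives, and by hand E stands on its plateau by then. What that flask reaches is then best told per litre: the last reading of E times the charge of L is 0.0232 M, and this molar ceiling, a reading with the scatter of one, is the concentration of E at which the readings come flat.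

L comes next. At 4.00 h L still holds 81.9 % of its charge in Saturday's flask, more than E does, so by hand a smaller charge of 0.080 M, with G and J as charged, reaches the same ceiling, which is 29.0 % of that charge.

G comes last. If each E takes one G, the ceiling uses 5.80 % of the 0.400 M charged, and no reading shows G or J directly. This reckoning commits to E near 11.6 % and leaves open what stops it.

The forecast gives 11.8 %, within 11.2 % to 12.6 %, which is above that reading, and for the end it gives forward and back rates have come level. In its words: “The reaction therefore stalls with both reagents plentiful”.

The flask gives 10.9 % of E, and its end is: G has run out first.

    L ⇌ X, rate k1*(cs1 - [X]) while solid is left; crystals form when [X] > cs1 (solubility = 13.0 mM, k = 0.00460 s⁻¹)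
    X + G → E (k = 0.00270 M⁻¹ s⁻¹)
    G → D (k = 4.20 × 10⁻⁴ s⁻¹)
    G + J → Z (k = 4.60 × 10⁻⁴ M⁻¹ s⁻¹)

At 12.0 h G, the limiting reagent, stands at 0 % of its charge in this flask, while D stands at 0.319 M. E there comes to 0.0219 M, below the ceiling of 0.0232 M read from Saturday's last reading. The neighbour flask charged with 0.080 M of L was reckoned at 29.0 % from that ceiling, and it stands at 27.4 %.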